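**Plan**
- Retrosynthesis: the ring oxygens at C2 (hydroxyl, Thiele–Winter acetoxylation) and C4 (carbonyl, Teuber oxidation) are removed first, leading back to a 3-methoxy-5-alkylphenol and, one carboxyl further, to a 4-O-methyl β-resorcylic ester.
- The resorcylate ring is cut at the bond between its ester-bearing carbon and the carbon that holds the side chain (future quinone C3), which is an intramolecular aldol of a 3,5,7-triketo ester. The open chain is then cut at C6–C7 (polyanion acylation) and at C2–C3 of a 3-oxohexadecanoate (Meldrum's acid acylation).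
- Enabling feature: the quinone ring carries oxygen on C1 and C5, both meta to the C3 side chain, and on C2 and C4, the pattern of a 5-alkylresorcinol oxidised twice. The side-chain oxygen at C2' lies where the 3-hydroxyl of a 3-hydroxyhexadecanoyl starter falls when a tetraketide folds C2 onto C7, and quinone C2 is the carbon that carried the carboxyl.
- Forward: C14 acid chloride → C16 β-keto ester → (R)-silyloxy Weinreb amide, joined to the C6 diketo ester to give the C22 open chain. Aldol closure and aromatisation form the only ring, followed by 4-O-methylation, decarboxylation, desilylation, para-oxidation, acetoxylation and deacetylation with air oxidation.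
- Stereochemistry: the single stereocentre (R at C2') comes from (R)-BINAP–ruthenium hydrogenation of the β-keto ester in step 2. It is carried as a silyl ether and finally acetylated on oxygen with retention.

Key step: step 6

Assumption: methyl 3,5-dioxohexanoate (8) is taken as a purchasable building block (otherwise one step from dehydroacetic acid with Mg(OMe)2 in methanol); triketo ester 9 is drawn in its keto form although it should exist as an enol mixture.

**Step 1**
Reactants: 1 tetradecanoyl (myristoyl) chloride; 2 Meldrum's acid (2,2-dimethyl-1,3-dioxane-4,6-dione)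
Product: 4 methyl 3-oxohexadecanoate, via tetradecanoyl Meldrum's acid 3 (not isolated)
Conditions: pyridine, CH2Cl2, 0 °C → rt; then MeOH, reflux
Reagents that add atoms: methanol, CO
Why: C-acylation of Meldrum's acid followed by methanolysis of the acyl Meldrum's acid through an acylketene, with loss of acetone and CO2, is the standard two-carbon homologation of an acid chloride to a β-keto ester.

**Step 2**
Reactants: 4 methyl 3-oxohexadecanoate
Product: 5 methyl (3R)-3-hydroxyhexadecanoate
Conditions: H2 (50 atm), RuCl2[(R)-BINAP] (0.1 mol%), MeOH, 50 °C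
Reagents that add atoms: none
Why: Noyori asymmetric hydrogenation, in which the ester carbonyl and the ketone chelate divalent ruthenium so that the (R)-BINAP ligand directs hydride to the face giving the (3R)-alcohol regardless of chain length, sets the only stereocentre of the target.

**Step 3**
Reactants: 5 methyl (3R)-3-hydroxyhexadecanoate
Product: 6 methyl (3R)-3-[(tert-butyldimethylsilyl)oxy]hexadecanoate
Conditions: TBSCl, imidazole, DMF, rt
Reagents that add atoms: tert-butyldimethylsilyl chloride (TBSCl), CC(C)(C)[Si](C)(C)Cl
Why: Standard imidazole-promoted silylation of a secondary alcohol masks the hydroxyl against the strong bases of steps 4 to 6 and later keeps it from lactonising onto the aryl ester.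

**Step 4**
Reactants: 6 methyl (3R)-3-[(tert-butyldimethylsilyl)oxy]hexadecanoate
Product: 7 (3R)-3-[(tert-butyldimethylsilyl)oxy]-N-methoxy-N-methylhexadecanamide
Conditions: MeNH(OMe)·HCl, i-PrMgCl, THF, −20 → 0 °C
Reagents that add atoms: N,O-dimethylhydroxylamine hydrochloride, CNOC.Cl
Why: Weinreb amide formation by aminolysis of the ester with the chloromagnesium amide proceeds at low temperature without disturbing the β-silyloxy group, and it provides an acyl donor whose α-methylene is less acidic than that of the ester and whose tetrahedral adduct is stable until quench.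

**Step 5**
Reactants: 7 (3R)-3-[(tert-butyldimethylsilyl)oxy]-N-methoxy-N-methylhexadecanamide; 8 methyl 3,5-dioxohexanoate
Product: 9 methyl (9R)-9-[(tert-butyldimethylsilyl)oxy]-3,5,7-trioxodocosanoate
Conditions: 8 (1.5 equiv), LiN(i-Pr)2 (LDA, 4.6 equiv), THF, −78 → 0 °C; then 7, −78 → 0 °C; AcOH, −78 °C
Reagents that add atoms: none
Why: C-acylation of a β-polycarbonyl polyanion, in which the trianion of 8 reacts at its terminal and most basic carbon (C6) while the N-methoxy-N-methylamide gives a chelated tetrahedral adduct that releases the C7 ketone only on the cold acidic quench, should deliver the open-chain triketo ester without over-addition and without touching the stereocentre.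

**Step 6**
Reactants: 9 methyl (9R)-9-[(tert-butyldimethylsilyl)oxy]-3,5,7-trioxodocosanoate
Product: 11 methyl 2,4-dihydroxy-6-[(2R)-2-[(tert-butyldimethylsilyl)oxy]pentadecyl]benzoate, via cyclic aldol adduct 10 (not isolated)
Conditions: aq. KHCO3/K2CO3 buffer (pH ≈ 9.5), MeOH–THF, 0 °C → rt
Reagents that add atoms: none
Why: In the buffered base the C2 methylene, flanked by the ester and the C3 ketone, is available as its enolate and adds to the C7 ketone carbonyl to give the six-membered aldol adduct 10, which loses water by an E1cB path and tautomerises at C3 and C5 to the arene, the irreversible aromatisation draining all reversible pre-equilibria. The closest known reaction type is the biomimetic aldol cyclisation of 3,5,7-triketo esters to orsellinate-type β-resorcylates. The one ring closes in a 6-(enolendo)-exo-trig aldol mode between C2 and C7, forming the bond from the ester-bearing carbon to the carbon that becomes quinone C3. No lasting stereocentre is created, since the two new centres of 10 vanish on aromatisation, and the C9 stereocentre is β and not α to the C7 ketone and so cannot epimerise. The step needs C2-to-C7 aldol closure to win over Claisen closure (C6 onto the ester C1), O-cyclisation to pyrones and aldol attack of C8 on C3: the methyl ester is the poorest electrophile of the chain and no magnesium or other chelating cation is present to template the Claisen mode, pyrone formation needs acid, and C8 is a singly activated, branched methylene far less acidic than C2. Loss of the silyloxy group by β-elimination should be held back because the C7 ketone enolises toward C6 within the β-diketone and not toward C8.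

**Step 7**
Reactants: 11 methyl 2,4-dihydroxy-6-[(2R)-2-[(tert-butyldimethylsilyl)oxy]pentadecyl]benzoate
Product: 12 methyl 2-hydroxy-4-methoxy-6-[(2R)-2-[(tert-butyldimethylsilyl)oxy]pentadecyl]benzoate
Conditions: MeI (1.1 equiv), K2CO3, acetone, rt
Reagents that add atoms: iodomethane, CI
Why: Williamson O-methylation should select the 4-hydroxyl because the 2-hydroxyl is tied up in a hydrogen bond to the ester carbonyl and is far less acidic and nucleophilic, so the two phenols are told apart here and not by statistical monomethylation of a symmetric resorcinol later.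

**Step 8**
Reactants: 12 methyl 2-hydroxy-4-methoxy-6-[(2R)-2-[(tert-butyldimethylsilyl)oxy]pentadecyl]benzoate
Product: 14 3-methoxy-5-[(2R)-2-[(tert-butyldimethylsilyl)oxy]pentadecyl]phenol, via free benzoic acid 13 (not isolated)
Conditions: KOH, MeOH–H2O, reflux; 1 M HCl to pH 4, 0 °C; then toluene, 100 °C
Reagents that add atoms: none
Why: Saponification followed by thermal protodecarboxylation should work because the free 2-hydroxy-4-methoxy-6-alkylbenzoic acid is readily ipso-protonated (ortho-hydroxyl and para-methoxyl donors, relief of ortho strain) and loses CO2 near 100 °C as orsellinic-type acids do, while the secondary silyl ether tolerates hydroxide and prevents closure to a dihydroisocoumarin lactone.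

**Step 9**
Reactants: 14 3-methoxy-5-[(2R)-2-[(tert-butyldimethylsilyl)oxy]pentadecyl]phenol
Product: 15 3-[(2R)-2-hydroxypentadecyl]-5-methoxyphenol
Conditions: 48% aq. HF, MeCN, rt
Reagents that add atoms: none
Why: Fluoride-driven desilylation cleaves the secondary silyl ether at silicon, leaving the C–O bond and hence the configuration untouched, and does not affect the phenol or the aryl methyl ether.

**Step 10**
Reactants: 15 3-[(2R)-2-hydroxypentadecyl]-5-methoxyphenol
Product: 16 2-[(2R)-2-hydroxypentadecyl]-6-methoxy-1,4-benzoquinone
Conditions: (KSO3)2NO (2.5 equiv), aq. KH2PO4, acetone, rt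
Reagents that add atoms: Fremy's salt (dipotassium nitrosodisulfonate), [K+].[K+].[O]N(S(=O)(=O)[O-])S(=O)(=O)[O-]
Why: Teuber oxidation, in which one equivalent of the nitroxyl radical abstracts the phenolic hydrogen and a second delivers oxygen to the free para position between the methoxy and alkyl groups, should give the para-quinone while leaving the secondary alcohol alone.

**Step 11**
Reactants: 16 2-[(2R)-2-hydroxypentadecyl]-6-methoxy-1,4-benzoquinone
Product: 18 (2R)-1-[2,3,6-tris(acetyloxy)-5-methoxyphenyl]pentadecan-2-yl acetate, via quinone monoacetate 17 (not isolated)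
Conditions: Ac2O, conc. H2SO4 (cat.), 0 °C → rt
Reagents that add atoms: acetic anhydride, CC(=O)OC(C)=O
Why: Thiele–Winter acetoxylation, preceded by fast acid-catalysed O-acetylation of the alcohol (C–O bond not broken, so retention), should add acetate at the ring CH next to the alkyl-bearing carbon, because the other ring CH is the electron-rich β-carbon of the methoxy-substituted vinylogous ester, and trap the adduct as the triacetoxyarene.

**Step 12**
Reactants: 18 (2R)-1-[2,3,6-tris(acetyloxy)-5-methoxyphenyl]pentadecan-2-yl acetate
Product: 20 (2R)-1-(2-hydroxy-5-methoxy-3,6-dioxocyclohexa-1,4-dien-1-yl)pentadecan-2-yl acetate (the target), via trihydroxyarene 19 (not isolated)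
Conditions: K2CO3, MeOH, 0 °C, air; then 1 M HCl
Reagents that add atoms: none
Why: Base-mediated methanolysis (transesterification) should cleave the three aryl acetates much faster than the secondary alkyl acetate because phenoxides are far better leaving groups, and the electron-rich 1,2,4-trihydroxyarene is autoxidised by air to the hydroxy-para-quinone, whose anion is stable to the mild base.

**Compound list**
1 | tetradecanoyl chloride (myristoyl chloride) | CCCCCCCCCCCCCC(=O)Cl | starting material
2 | Meldrum's acid (2,2-dimethyl-1,3-dioxane-4,6-dione) | CC1(C)OC(=O)CC(=O)O1 | starting material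
3 | 5-(1-hydroxytetradecylidene)-2,2-dimethyl-1,3-dioxane-4,6-dione (tetradecanoyl Meldrum's acid, enol form) | CCCCCCCCCCCCCC(O)=C1C(=O)OC(C)(C)OC1=O | intermediate
4 | methyl 3-oxohexadecanoate | CCCCCCCCCCCCCC(=O)CC(=O)OC | intermediate
5 | methyl (3R)-3-hydroxyhexadecanoate | CCCCCCCCCCCCC[C@H](CC(=O)OC)O | intermediate
6 | methyl (3R)-3-[(tert-butyldimethylsilyl)oxy]hexadecanoate | CCCCCCCCCCCCC[C@H](CC(=O)OC)O[Si](C)(C)C(C)(C)C | intermediate
7 | (3R)-3-[(tert-butyldimethylsilyl)oxy]-N-methoxy-N-methylhexadecanamide | CCCCCCCCCCCCC[C@H](CC(=O)N(C)OC)O[Si](C)(C)C(C)(C)C | intermediate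
8 | methyl 3,5-dioxohexanoate | COC(=O)CC(=O)CC(C)=O | starting material
9 | methyl (9R)-9-[(tert-butyldimethylsilyl)oxy]-3,5,7-trioxodocosanoate | CCCCCCCCCCCCC[C@H](CC(=O)CC(=O)CC(=O)CC(=O)OC)O[Si](C)(C)C(C)(C)C | intermediate
10 | methyl 2-hydroxy-4,6-dioxo-2-[(2R)-2-[(tert-butyldimethylsilyl)oxy]pentadecyl]cyclohexane-1-carboxylate (mixture at the two transient ring centres) | CCCCCCCCCCCCC[C@H](CC1(O)CC(=O)CC(=O)C1C(=O)OC)O[Si](C)(C)C(C)(C)C | intermediate
11 | methyl 2,4-dihydroxy-6-[(2R)-2-[(tert-butyldimethylsilyl)oxy]pentadecyl]benzoate | CCCCCCCCCCCCC[C@H](Cc1cc(O)cc(O)c1C(=O)OC)O[Si](C)(C)C(C)(C)C | intermediate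
12 | methyl 2-hydroxy-4-methoxy-6-[(2R)-2-[(tert-butyldimethylsilyl)oxy]pentadecyl]benzoate | CCCCCCCCCCCCC[C@H](Cc1cc(OC)cc(O)c1C(=O)OC)O[Si](C)(C)C(C)(C)C | intermediate
13 | 2-hydroxy-4-methoxy-6-[(2R)-2-[(tert-butyldimethylsilyl)oxy]pentadecyl]benzoic acid | CCCCCCCCCCCCC[C@H](Cc1cc(OC)cc(O)c1C(=O)O)O[Si](C)(C)C(C)(C)C | intermediate
14 | 3-methoxy-5-[(2R)-2-[(tert-butyldimethylsilyl)oxy]pentadecyl]phenol | CCCCCCCCCCCCC[C@H](Cc1cc(O)cc(OC)c1)O[Si](C)(C)C(C)(C)C | intermediate
15 | 3-[(2R)-2-hydroxypentadecyl]-5-methoxyphenol | CCCCCCCCCCCCC[C@H](Cc1cc(O)cc(OC)c1)O | intermediate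
16 | 2-[(2R)-2-hydroxypentadecyl]-6-methoxycyclohexa-2,5-diene-1,4-dione | CCCCCCCCCCCCC[C@H](CC1=CC(=O)C=C(OC)C1=O)O | intermediate
17 | (2R)-1-(5-methoxy-3,6-dioxocyclohexa-1,4-dien-1-yl)pentadecan-2-yl acetate | CCCCCCCCCCCCC[C@H](CC1=CC(=O)C=C(OC)C1=O)OC(C)=O | intermediate
18 | (2R)-1-[2,3,6-tris(acetyloxy)-5-methoxyphenyl]pentadecan-2-yl acetate | CCCCCCCCCCCCC[C@H](Cc1c(OC(C)=O)c(OC(C)=O)cc(OC)c1OC(C)=O)OC(C)=O | intermediate
19 | (2R)-1-(2,3,6-trihydroxy-5-methoxyphenyl)pentadecan-2-yl acetate | CCCCCCCCCCCCC[C@H](Cc1c(O)c(O)cc(OC)c1O)OC(C)=O | intermediate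
20 | (2R)-1-(2-hydroxy-5-methoxy-3,6-dioxocyclohexa-1,4-dien-1-yl)pentadecan-2-yl acetate | CCCCCCCCCCCCC[C@H](CC1=C(O)C(=O)C=C(OC)C1=O)OC(C)=O | target

**Step count**
Total steps: 12. Longest linear sequence: 12 steps (1 → 20; 2 and 8 enter as purchased building blocks).

**Steps most likely to fail**

Step 5. Proton transfer between the trianion and the amide or the product may leave the acylation incomplete, and the triketo ester may cyclise in an uncontrolled way during the quench. The fallback sets out from 7 and returns at 9, carrying the ester terminus masked as a dioxinone. 2,2,6-Trimethyl-4H-1,3-dioxin-4-one is deprotonated with LiN(SiMe3)2 and C-acetylated with acetyl chloride to give 2,2-dimethyl-6-(2-oxopropyl)-4H-1,3-dioxin-4-one F1. The dianion of F1 (LDA, 2 equiv, THF, −78 °C) is acylated at its terminal methyl by 7 to give the diketo-dioxinone 6-[(6R)-6-[(tert-butyldimethylsilyl)oxy]-2,4-dioxononadecyl]-2,2-dimethyl-4H-1,3-dioxin-4-one F2. Heating F2 in toluene at 110 °C with methanol expels acetone by a retro-hetero-Diels–Alder reaction, and the acylketene is trapped by methanol to give 9, ready for step 6.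

Step 6. Ring closure may take another mode (Claisen closure onto the ester, O-cyclisation to pyrones, aldol from C8), or the silyloxy group may be lost by β-elimination next to the C7 ketone. The fallback sets out from 6 and returns at 11, building the same ring by a Michael–Dieckmann sequence and a dehydrogenation. Ester 6 is reduced with i-Bu2AlH (CH2Cl2, −78 °C) to (3R)-3-[(tert-butyldimethylsilyl)oxy]hexadecanal F3. A Wittig reaction with Ph3P=CHC(O)CH3 gives (3E,6R)-6-[(tert-butyldimethylsilyl)oxy]nonadec-3-en-2-one F4. Michael addition of dimethyl malonate and Dieckmann closure onto the methyl ketone (NaOMe, MeOH, reflux) give methyl 2,4-dioxo-6-[(2R)-2-[(tert-butyldimethylsilyl)oxy]pentadecyl]cyclohexane-1-carboxylate F5. Bromination–dehydrobromination (Br2, DMF, 0 °C → rt) aromatises F5 to 11.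

Step 12. The side-chain acetate may be lost during methanolysis of the aryl acetates, or the hydroxyquinone may degrade in base. The fallback sets out from 16 and returns at 20, introducing the ring hydroxyl without any aryl acetate. Quinone alcohol 16 is acetylated (Ac2O, pyridine, CH2Cl2, 0 °C) and 17 is isolated. Nucleophilic epoxidation (t-BuOOH, DBU, CH2Cl2, 0 °C) of the alkyl-substituted double bond, the one not deactivated by the methoxy group, gives (2R)-1-(3-methoxy-2,5-dioxo-7-oxabicyclo[4.1.0]hept-3-en-1-yl)pentadecan-2-yl acetate F6. Brief treatment with conc. H2SO4 at 0 °C isomerises the epoxide to the hydroxyquinone, with oxygen remaining on the former CH carbon, to give 20.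

**Further compounds**
F1 | step 5 | 2,2-dimethyl-6-(2-oxopropyl)-4H-1,3-dioxin-4-one | CC(=O)CC1=CC(=O)OC(C)(C)O1
F2 | step 5 | 6-[(6R)-6-[(tert-butyldimethylsilyl)oxy]-2,4-dioxononadecyl]-2,2-dimethyl-4H-1,3-dioxin-4-one | CCCCCCCCCCCCC[C@H](CC(=O)CC(=O)CC1=CC(=O)OC(C)(C)O1)O[Si](C)(C)C(C)(C)C
F3 | step 6 | (3R)-3-[(tert-butyldimethylsilyl)oxy]hexadecanal | CCCCCCCCCCCCC[C@H](CC=O)O[Si](C)(C)C(C)(C)C
F4 | step 6 | (3E,6R)-6-[(tert-butyldimethylsilyl)oxy]nonadec-3-en-2-one | CCCCCCCCCCCCC[C@H](C/C=C/C(C)=O)O[Si](C)(C)C(C)(C)C
F5 | step 6 | methyl 2,4-dioxo-6-[(2R)-2-[(tert-butyldimethylsilyl)oxy]pentadecyl]cyclohexane-1-carboxylate (mixture at the two ring centres) | CCCCCCCCCCCCC[C@H](CC1CC(=O)CC(=O)C1C(=O)OC)O[Si](C)(C)C(C)(C)C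
F6 | step 12 | (2R)-1-(3-methoxy-2,5-dioxo-7-oxabicyclo[4.1.0]hept-3-en-1-yl)pentadecan-2-yl acetate (mixture at the two epoxide carbons) | CCCCCCCCCCCCC[C@H](CC12OC1C(=O)C=C(OC)C2=O)OC(C)=O
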